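The ochre run opened the meeting: at 50.0 min its Eb and Ky together came to 94.1% of the charge, but in violet to 68.7%.

| flask | Ky | remark | time |
|---|---|---|---|
| ochre | 0.0098 M | run made earlier |  |
| green | 0.034 M | run made earlier |  |
| violet | 0.077 M | run made earlier |  |
| dusk | 0.012 M |  | 50 min |
| autumn | 0.025 M |  | 50 min |
| winter | 0.10 M |  | 50 min |
| midnight | 0.047 M |  | 50 min |

- ochre (time / min: Eb / %, Ky / %): 4.00: 9.2, 90.7; 12.0: 24.1, 75.1; 25.0: 41.9, 55.8; 40.0: 58.7, 39.5; 50.0: 62.1, 32.0
- green (time / min: Eb / %, Ky / %): 4.00: 9.5, 89.8; 12.0: 22.0, 73.1; 25.0: 38.4, 53.0; 40.0: 47.9, 38.6; 50.0: 49.9, 35.9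
- violet (time / min: Eb / %, Ky / %): 4.00: 8.0, 88.3; 8.00: 13.2, 77.6; 15.0: 23.1, 63.9; 25.0: 31.9, 49.7; 50.0: 35.0, 33.7

(readings scatter by 1 percentage point)

- the analysis behind the earlier runs scatters by 1 percentage point, standard deviation

- the flasks put in order of amount of Eb, in percent of the Ky charged, best first, at 50 min (dusk / autumn / winter / midnight)
- the amount of Eb, in percent of the Ky charged of the flask you put first, at 50 min
- the amount of Eb, in percent of the Ky charged of the flask you put last, at 50 min

The first speaker noted that the readings of Ky left at that time were close, 32.0% in ochre and 33.7% in violet, so these two flasks differed mainly in what the used Ky had become.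

The second speaker proposed dividing one rate by the other so that time drops out. If the unseen loss is second order in Ky and Eb formation first order, their quotient goes as [Ky]. She therefore took the loss ratio, a selectivity factor read upside down: used Ky not found as Eb, over Eb found. Divided by the charge, it read 9.69 L mol⁻¹ in ochre, 8.37 L mol⁻¹ in green and, in violet, 11.6 L mol⁻¹, each with the scatter of its readings. She held the reading time fixed, because violet's ratio still rose, from 0.577 at 25.0 min to 0.894 at 50.0 min.

Her own reckoning, with violet's figure and violet's Ky left, put winter at 30.7%.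

The forecast read dusk > autumn > midnight > winter, with dusk at 61% (58% to 64%) and winter at 29% (24% to 32%), on the ground that “a side loss higher order in Ky competes with Eb formation”. Her figure stood 1.7 percentage points above its winter value.

The flasks gave dusk > autumn > midnight > winter: dusk 60.5%, autumn 53.9%, midnight 45.2%, winter 31.9%, which is 0.10 points under the top of the forecast's range.

    Ky ⇌ Eb + Ul (K = 0.0477 M, k = 3.79 × 10⁻⁴ s⁻¹)
    Ky + Eb → KyEb (k = 0.00244 L mol⁻¹ s⁻¹)
    2 Ky → Ky2 (k = 0.00109 L mol⁻¹ s⁻¹)

Neither dusk nor winter has come to rest. Winter's loss ratio per charge stands at 11.7 L mol⁻¹ at 50.0 min, and its Eb, each step taken net, is already made more slowly than it is used up, at 0.612 of that rate. In dusk, violet's reading of 11.6 L mol⁻¹ times the charge gives a ratio of 0.139, and the flask shows 0.105 at 50.0 min. Left until 500 min, dusk holds 64.7% of Eb, up from 60.5%, at a ratio of 0.366. Over the same time winter's ratio climbs to 8.42 and its Eb falls to 9.87%.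

The earlier runs and the new flask stem from a simulated flask with constants of no real substance; the scatter is artificial.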